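**Conventions.** Compound numbers are those of the steps and of the compound list. ArB is the complete protected ring B: 4-methoxy-3-(3-methylbut-2-enyl)-5-[(E)-3-methyl-3-(triethylsilyloxy)but-1-enyl]phenyl.

**Remark on the chemistry (assumption).** The (Sa,Sc,Sc) enantiomer of the phosphoramidite ligand in step 11 is taken to be the one that delivers the (S)-ether. If the sense of induction is the opposite, the mirror-image ligand is used and nothing else changes.

## Analysis of the target

Compound 23 is a (2S)-flavanone. Ring A is a phloroglucinol-type benzene with free hydroxyls at C5 and C7, and it is fused to ring C, the dihydropyranone O1–C2–C3–C4(=O). C2 carries ring B, a 1,3,4,5-tetrasubstituted benzene whose 4'-methoxy group is flanked by a 3'-prenyl group and a 5'-(E)-3-hydroxy-3-methylbut-1-enyl group.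

C2 is the only stereocentre. It is benzylic, bonded to O1 and β to the C4 carbonyl, so enolisation towards C3 can expel the ring A phenoxide (retro-oxa-Michael opening to the 2'-hydroxychalcone) and return racemic material.

The sensitive groups are:
- the free flavanone itself (base, heat);
- the tertiary alcohol, which is allylic and conjugated with ring B and therefore ionises or dehydrates under acid;
- the electron-rich prenyl alkene;
- the two phenols.

The synthesis is hard in three places. C2 must be set and kept without passing through a flavanone enolate, the three oxygens of ring A must be told apart, and ring B needs three different contiguous substituents placed without ambiguity.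

The strategy rests on one feature: C3 (a methylene) and C4 (a ketone carbon) are together the hydrolysed form of a C3=C4 enol ether. Ring C can therefore be closed as an alkene between a vinyl group on C2 (the branched carbon of an allyl aryl ether on O1) and the silyl enol ether of an acetyl group on ring A. The ketone then appears only in the final unmasking.

## Retrosynthetic reasoning

**23 from 21 (through 22).** The last operation removes all silicon. Four Si–O bonds are cut: the enol ether on O4, the aryl ethers on O5 and O7, and the tertiary ether of the side chain. Cleavage of the enol ether and protonation at C3 give the ketone 22, and the remaining silyl groups then leave. This order places the only moment at which a free flavanone exists at the very end, under buffered fluoride. The side-chain alcohol is carried as a triethylsilyl ether, because a bulkier silyl group on a tertiary carbon would not leave under conditions mild enough for the flavanone.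

**21 from 20.** The C3=C4 bond of ring C is cut. Cutting here, and not at O1–C2 or C4–C4a of a ketone-level intermediate, means the ring is formed with C4 masked, so the enolate that opens flavanones cannot exist during ring formation. The forward reaction is a ring-closing metathesis between the vinyl group on C2 and the 1-silyloxyvinyl group on ring A of 20. The acetyl methyl carbon and the terminal vinyl carbon leave together as the volatile two-carbon alkene. The reaction must close a six-membered ring onto a 1,1-disubstituted enol ether and leave the prenyl and styrenyl alkenes and C2 untouched.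

**20 from 19.** The enol O–Si bond is cut. The acetyl group of 19 has a single enolisable position, so soft enolisation with a silyl triflate and an amine can give only the required terminal enol ether.

**19 from 15 and 18.** The O1–C2 bond is cut. This is the bond next to the only stereocentre, and C2 is allylic in 19, so it can be made by an asymmetric allylic etherification of the linear cinnamyl carbonate 15 with the phenol 18. The forward reaction has to give the branched regioisomer and the (S) configuration. Both are properties of iridium phosphoramidite catalysis with aryl-substituted allyl units.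

**18 from 16.** Two Si–O bonds are cut. The three hydroxyls of 16 are differentiated by the hydrogen bond to the acetyl group: the para hydroxyl and one ortho hydroxyl are silylated, and the chelated one stays free for the etherification.

**15 from 10 and 11.** The carbonate is traced through the allylic alcohol 14 and the ester 12 to the aldehyde 10 and the phosphonate 11. The C=C bond made by the olefination places the aldehyde carbon of 10 at what becomes C2 and the phosphonate carbon at what becomes C3. The ester carbon is reduced and later lost in the metathesis.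

**10 from 7 and 8.** The aryl–alkenyl bond of the side chain is cut. A Heck reaction of the bromide 7 with the tertiary allylic alcohol 8 gives 9 with the (E) geometry and the complete hydroxyalkenyl chain in one step, and silylation gives 10.

**7 from 1 and 2.** The prenyl C–C bond is cut through an aromatic Claisen rearrangement. The phenol oxygen of 1 is used first as the anchor for a 1,1-dimethylpropargyl group (3), which is reduced to the 1,1-dimethylallyl ether 4. The ether rearranges to the only free ortho position (6), and the oxygen then becomes the methoxy group of 7. The bromine of 1 blocks the other ortho position and serves afterwards as the handle for the Heck reaction.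

## Alternatives that were turned down

**Alternative 1:** Disconnection of C4–C4a. The forward key step activates the (S)-β-aryloxy acid A1, (S)-3-[3,5-bis(triisopropylsilyloxy)phenoxy]-3-[3-iodo-4-methoxy-5-(3-methylbut-2-enyl)phenyl]propanoic acid, as a mixed anhydride, which acylates ring A ortho to O1 and gives the iodoflavanone A2.
- For it: ring A enters as a symmetric ether, so both ortho positions are the same and no regiochemical question arises. The etherification that sets C2 would use an unchelated, unhindered phenoxide, which is easier than the phenoxide of 18. No carbon is sacrificed. On these three points it is stronger than the chosen route.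
- Against it: the activated acid is a β-aryloxy acyl electrophile, and loss of the electron-rich aryloxide from C2 (elimination to the cinnamic acid, or ionisation at the benzylic carbon) competes with acylation and erodes C2. The strong acid released is not compatible with the tertiary allylic oxygen function, which is why A2 carries iodine in its place. The side chain must then be attached by a hot, basic palladium coupling on a flavanone with its ketone free, which are the conditions under which flavanones open. Turning the vinyl group into the acid also costs extra oxidation steps.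
- Comparison: the chosen route offers a neutral ring closure that tolerates the finished ring B and keeps the ketone masked until the last step.

**Alternative 2:** Disconnection of ring A (C8–C8a, C7–C8, C5–C6 and C4a–C5). The forward key step irradiates the diazo ketone A3, (S)-6-(diazoacetyl)-2-ArB-2,3-dihydropyran-4-one, with the siloxyalkyne A4, (triisopropylsilyloxy)ethyne. Wolff rearrangement gives a vinylketene, which adds A4 to a cyclobutenone; ring opening and 6π closure then give the phenol A5.
- For it: the 5-hydroxyl and the 7-silyloxy group are differentiated by construction, with regiochemistry fixed by the polarity of the ynol ether, and four C–C bonds form in one operation. On differentiation of the ring A oxygens it is stronger.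
- Against it: ring A is the one part of the target that can be bought intact (16), so the key step is spent on the easy part, while the stereocentre, now in a 2-aryl-dihydropyranone, still has to be made by a separate asymmetric step. Ultraviolet light meets the (E)-styrenyl chromophore of ring B (E/Z isomerisation, cycloaddition) and an enone. Preparing A3 requires selective functionalisation of one of two ketones.
- Comparison: the route is clearly longer. The chosen route needs only a chelation-controlled bis-silylation to tell the oxygens apart and closes its ring thermally.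

**Alternative 3:** Disconnection of C2–C3. The forward key step decomposes the diazo ketone A6, 2-diazo-1-[2-(ArB-methoxy)-4,6-bis(triisopropylsilyloxy)phenyl]ethanone, on a chiral dirhodium tetracarboxylate. The carbene inserts into one of the two enantiotopic benzylic C–H bonds and gives the flavanone A7, which is identical with 22.
- For it: it is the shortest plan. The ether is made by a simple benzylation, the aldehyde needs no homologation, ring and stereocentre are formed together, and no carbon is sacrificed. On step count it is stronger than the chosen route.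
- Against it: the carbene is of the acceptor-only kind and sits five atoms from the lone pairs of O1. Oxonium ylide formation followed by a benzyl shift to a 2-benzylbenzofuranone is the expected competitor of insertion to the six-membered ring. The electron-rich prenyl alkene invites cyclopropanation and the oxygenated arenes invite aromatic addition. Enantiocontrol rests entirely on the catalyst distinguishing two hydrogens, in the diazo ketone class where that induction is least dependable. A6 must also be made from a hindered 2,6-dioxygenated benzoic acid.
- Comparison: the chosen route sets C2 in a separate, well-understood catalytic step that can be assayed before the ring is closed, and its ring closure takes its chemoselectivity from the substitution pattern of the alkenes.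

Key step: step 13

## Route

**Step 1**
Reactants: 1 3-bromo-4-hydroxybenzaldehyde; 2 3-chloro-3-methylbut-1-yne
Product: 3 3-bromo-4-[(2-methylbut-3-yn-2-yl)oxy]benzaldehyde
Conditions: K2CO3, KI (cat.), CuI (cat.), acetone, 56 °C
Reagents that add atoms: none
Why: Copper-assisted O-alkylation of a phenoxide with a tertiary propargylic chloride, which reacts through a copper acetylide ion pair and so tolerates the tertiary centre; the formyl-activated phenol of 1 is acidic and a good partner.

**Step 2**
Reactants: 3 3-bromo-4-[(2-methylbut-3-yn-2-yl)oxy]benzaldehyde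
Product: 4 3-bromo-4-[(2-methylbut-3-en-2-yl)oxy]benzaldehyde
Conditions: H2 (1 atm), Pd/CaCO3 poisoned with Pb(OAc)2, quinoline, EtOAc, rt
Reagents that add atoms: none
Why: Lindlar semi-hydrogenation stops at the alkene, and the poisoned catalyst should leave the aryl bromide and the aldehyde alone.

**Step 3**
Reactants: 4 3-bromo-4-[(2-methylbut-3-en-2-yl)oxy]benzaldehyde
Product: 6 3-bromo-4-hydroxy-5-(3-methylbut-2-enyl)benzaldehyde, via Claisen dienone 5 (not isolated)
Conditions: PhNEt2, 135 °C
Reagents that add atoms: none
Why: Aromatic Claisen rearrangement; the [3,3] shift can end productively only at C5 because the other ortho position carries bromine, and dienone 5 tautomerises to the phenol. The allyl inversion of the shift turns the 1,1-dimethylallyl ether into a prenyl group, and the geminal methyl groups lower the temperature needed.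

**Step 4**
Reactants: 6 3-bromo-4-hydroxy-5-(3-methylbut-2-enyl)benzaldehyde
Product: 7 3-bromo-4-methoxy-5-(3-methylbut-2-enyl)benzaldehyde
Conditions: MeI, K2CO3, DMF, rt
Reagents that add atoms: iodomethane, CI
Why: Williamson methylation; the phenol is hindered on both sides but acidic, and a small electrophile in a dipolar solvent should suffice.

**Step 5**
Reactants: 7 3-bromo-4-methoxy-5-(3-methylbut-2-enyl)benzaldehyde; 8 2-methylbut-3-en-2-ol
Product: 9 3-[(E)-3-hydroxy-3-methylbut-1-enyl]-4-methoxy-5-(3-methylbut-2-enyl)benzaldehyde
Conditions: Pd(OAc)2 (5 mol%), P(o-tol)3 (10 mol%), Et3N, DMF, 100 °C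
Reagents that add atoms: none
Why: Mizoroki–Heck reaction; insertion at the unhindered terminal carbon of 8 and syn β-hydride elimination give the (E)-alkene. The carbinol carbon has no hydrogen, so the allylic alcohol cannot isomerise to a ketone, and the trisubstituted prenyl alkene is too hindered to insert.

**Step 6**
Reactants: 9 3-[(E)-3-hydroxy-3-methylbut-1-enyl]-4-methoxy-5-(3-methylbut-2-enyl)benzaldehyde
Product: 10 4-methoxy-3-(3-methylbut-2-enyl)-5-[(E)-3-methyl-3-(triethylsilyloxy)but-1-enyl]benzaldehyde (ArB–CHO)
Conditions: Et3SiOTf, 2,6-lutidine, CH2Cl2, −78 to 0 °C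
Reagents that add atoms: triethylsilyl trifluoromethanesulfonate, CC[Si](CC)(CC)OS(=O)(=O)C(F)(F)F
Why: Silylation of a tertiary alcohol with a silyl triflate and a hindered pyridine; the non-enolisable aldehyde is inert. The triethylsilyl group should survive steps 7 to 13 and still leave under the buffered fluoride of step 14.

**Step 7**
Reactants: 10 ArB–CHO; 11 triethyl phosphonoacetate
Product: 12 ethyl (E)-3-ArB-prop-2-enoate
Conditions: NaH, THF, 0 °C to rt
Reagents that add atoms: none
Why: Horner–Wadsworth–Emmons olefination; the stabilised phosphonate anion gives the (E)-cinnamate.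

**Step 8**
Reactants: 12 ethyl (E)-3-ArB-prop-2-enoate
Product: 14 (E)-3-ArB-prop-2-en-1-ol, via enal 13 (not isolated)
Conditions: i-Bu2AlH (2.5 equiv), CH2Cl2, −78 to 0 °C; aq. KNaC4H4O6 (potassium sodium tartrate)
Reagents that add atoms: none
Why: 1,2-Reduction of the unsaturated ester by the aluminium hydride through enal 13 to the allylic alcohol; conjugate reduction is not expected at low temperature and the silyl ether is untouched.

**Step 9**
Reactants: 14 (E)-3-ArB-prop-2-en-1-ol
Product: 15 methyl (E)-3-ArB-prop-2-enyl carbonate
Conditions: ClCO2Me, pyridine, CH2Cl2, 0 °C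
Reagents that add atoms: methyl chloroformate, COC(=O)Cl
Why: Acylation of the primary allylic alcohol gives the linear methyl carbonate, the usual electrophile for iridium-catalysed allylic substitution.

**Step 10**
Reactants: 16 2',4',6'-trihydroxyacetophenone
Product: 18 2'-hydroxy-4',6'-bis(triisopropylsilyloxy)acetophenone, via 4'-monosilyl ether 17 (not isolated)
Conditions: i-Pr3SiCl (2.1 equiv), imidazole, DMF, 0 °C to rt
Reagents that add atoms: triisopropylsilyl chloride, CC(C)[Si](Cl)(C(C)C)C(C)C
Why: Silylation follows acidity and accessibility: the 4'-hydroxyl reacts first (17), then one of the two equivalent ortho hydroxyls. The last hydroxyl is held in a hydrogen bond to the carbonyl and should stay free.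

**Step 11**
Reactants: 15 methyl (E)-3-ArB-prop-2-enyl carbonate; 18 2'-hydroxy-4',6'-bis(triisopropylsilyloxy)acetophenone
Product: 19 2'-[(S)-1-ArB-prop-2-enyloxy]-4',6'-bis(triisopropylsilyloxy)acetophenone
Conditions: 18 (1.5 equiv), LiN(SiMe3)2, THF, 0 °C; then 15, [Ir(cod)Cl]2 (2 mol%), (Sa,Sc,Sc)-O,O'-(1,1'-binaphthyl-2,2'-diyl)-N,N-bis(1-phenylethyl)phosphoramidite (4 mol%, pre-activated with n-PrNH2), THF, rt
Reagents that add atoms: none
Why: Iridium-catalysed asymmetric allylic etherification; ionisation of 15 gives an allyliridium intermediate that the phenoxide attacks at the aryl-substituted terminus, giving the branched ether. The cyclometallated phosphoramidite complex leaves one face of the allyl unit open, which sets C2 as (S). The reaction is stopped at full conversion so that the product cannot re-ionise.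

**Step 12**
Reactants: 19 2'-[(S)-1-ArB-prop-2-enyloxy]-4',6'-bis(triisopropylsilyloxy)acetophenone
Product: 20 tert-butyldimethylsilyl enol ether of 19: (S)-1-ArB-prop-2-enyl 2-[1-(tert-butyldimethylsilyloxy)vinyl]-3,5-bis(triisopropylsilyloxy)phenyl ether
Conditions: t-BuMe2SiOTf (1.5 equiv), Et3N (3 equiv), CH2Cl2, −78 to 0 °C
Reagents that add atoms: tert-butyldimethylsilyl trifluoromethanesulfonate, CC(C)(C)[Si](C)(C)OS(=O)(=O)C(F)(F)F
Why: Soft enolisation; the carbonyl oxygen is silylated and the amine removes a proton from the methyl group, the only α-position. Excess amine and low temperature keep the medium non-acidic so that the doubly activated allyl benzyl ether is not ionised.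

**Step 13**
Reactants: 20 tert-butyldimethylsilyl enol ether of 19
Product: 21 (S)-2-ArB-4-(tert-butyldimethylsilyloxy)-5,7-bis(triisopropylsilyloxy)-2H-chromene
Conditions: (H2IMes)(PCy3)Cl2Ru=CHPh (second-generation Grubbs catalyst, 10 mol%), 1,4-benzoquinone (20 mol%), toluene (5 mM), 60 °C, argon sparge, dark
Reagents that add atoms: none
Why: The reaction is a ring-closing metathesis of a silyl enol ether. The ruthenium alkylidene should load on the monosubstituted vinyl group on C2, the only unhindered terminal alkene, and the new alkylidene at C3 adds across the 1,1-disubstituted enol ether; the ruthenacyclobutane carries C4, with its silyloxy and aryl substituents, at the position remote from ruthenium and collapses to the C3=C4 bond and Ru=CH2, which releases the two methylene groups as ethylene. The closest known reactions are the ring-closing metathesis of acyclic silyl enol ethers to cyclic ones and of 2-alkenylphenyl allyl ethers to 2H-chromenes. Ring C closes as a six-membered ring with the new alkene inside the ring; the ortho relation of O1 and the enol ether on ring A holds the two alkenes within reach, and the argon stream removes ethylene so that the closure is not reversed. No stereocentre is formed, and C2 is not a reacting atom and keeps its configuration. The step needs chemoselectivity among four alkenes: the prenyl group is trisubstituted, the styrenyl alkene is 1,2-disubstituted next to a quaternary carbon, and both sit meta to C1', so no unstrained ring could form from them. It also needs the vinyl group to stay in place, and 1,4-benzoquinone is added to intercept ruthenium hydrides that would move the double bond towards O1 and destroy C2. High dilution disfavours dimerisation through the vinyl groups, and darkness and moderate temperature avoid electrocyclic opening of the 2H-chromene.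

**Step 14**
Reactants: 21 (S)-2-ArB-4-(tert-butyldimethylsilyloxy)-5,7-bis(triisopropylsilyloxy)-2H-chromene
Product: 23 (2S)-5,7-dihydroxy-2-{3-[(E)-3-hydroxy-3-methylbut-1-enyl]-4-methoxy-5-(3-methylbut-2-enyl)phenyl}chroman-4-one (EANPDB:LEGU_00041), via silylated flavanone 22 (not isolated)
Conditions: Bu4NF, AcOH (1:1, 6 equiv), THF, 0 °C to rt
Reagents that add atoms: none
Why: Fluoride should cleave the enol Si–O bond first; the enolate is protonated at C3 by acetic acid to give ketone 22, and the two aryl silyl ethers and the tertiary triethylsilyl ether follow. The acetic acid keeps the medium below the basicity at which a flavanone enolate would expel O1, so C2 should stay (S).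

## Compound list

1 | 3-bromo-4-hydroxybenzaldehyde | O=Cc1ccc(O)c(Br)c1 | starting material
2 | 3-chloro-3-methylbut-1-yne | CC(C)(Cl)C#C | starting material
3 | 3-bromo-4-[(2-methylbut-3-yn-2-yl)oxy]benzaldehyde | O=Cc1ccc(OC(C)(C)C#C)c(Br)c1 | intermediate
4 | 3-bromo-4-[(2-methylbut-3-en-2-yl)oxy]benzaldehyde | O=Cc1ccc(OC(C)(C)C=C)c(Br)c1 | intermediate
5 | 5-bromo-3-(3-methylbut-2-enyl)-4-oxocyclohexa-1,5-diene-1-carbaldehyde (Claisen dienone, not isolated) | O=CC1=CC(CC=C(C)C)C(=O)C(Br)=C1 | intermediate
6 | 3-bromo-4-hydroxy-5-(3-methylbut-2-enyl)benzaldehyde | O=Cc1cc(Br)c(O)c(CC=C(C)C)c1 | intermediate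
7 | 3-bromo-4-methoxy-5-(3-methylbut-2-enyl)benzaldehyde | COc1c(Br)cc(C=O)cc1CC=C(C)C | intermediate
8 | 2-methylbut-3-en-2-ol | C=CC(C)(C)O | starting material
9 | 3-[(E)-3-hydroxy-3-methylbut-1-enyl]-4-methoxy-5-(3-methylbut-2-enyl)benzaldehyde | COc1c(/C=C/C(C)(C)O)cc(C=O)cc1CC=C(C)C | intermediate
10 | 4-methoxy-3-(3-methylbut-2-enyl)-5-[(E)-3-methyl-3-(triethylsilyloxy)but-1-enyl]benzaldehyde | COc1c(/C=C/C(C)(C)O[Si](CC)(CC)CC)cc(C=O)cc1CC=C(C)C | intermediate
11 | triethyl phosphonoacetate | CCOC(=O)CP(=O)(OCC)OCC | starting material
12 | ethyl (E)-3-ArB-prop-2-enoate | CCOC(=O)/C=C/c1cc(CC=C(C)C)c(OC)c(/C=C/C(C)(C)O[Si](CC)(CC)CC)c1 | intermediate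
13 | (E)-3-ArB-prop-2-enal (not isolated) | O=C/C=C/c1cc(CC=C(C)C)c(OC)c(/C=C/C(C)(C)O[Si](CC)(CC)CC)c1 | intermediate
14 | (E)-3-ArB-prop-2-en-1-ol | OC/C=C/c1cc(CC=C(C)C)c(OC)c(/C=C/C(C)(C)O[Si](CC)(CC)CC)c1 | intermediate
15 | methyl (E)-3-ArB-prop-2-enyl carbonate | COC(=O)OC/C=C/c1cc(CC=C(C)C)c(OC)c(/C=C/C(C)(C)O[Si](CC)(CC)CC)c1 | intermediate
16 | 2',4',6'-trihydroxyacetophenone | CC(=O)c1c(O)cc(O)cc1O | starting material
17 | 2',6'-dihydroxy-4'-(triisopropylsilyloxy)acetophenone (not isolated) | CC(=O)c1c(O)cc(O[Si](C(C)C)(C(C)C)C(C)C)cc1O | intermediate
18 | 2'-hydroxy-4',6'-bis(triisopropylsilyloxy)acetophenone | CC(=O)c1c(O)cc(O[Si](C(C)C)(C(C)C)C(C)C)cc1O[Si](C(C)C)(C(C)C)C(C)C | intermediate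
19 | 2'-[(S)-1-ArB-prop-2-enyloxy]-4',6'-bis(triisopropylsilyloxy)acetophenone | CC(=O)c1c(O[C@H](c2cc(CC=C(C)C)c(OC)c(/C=C/C(C)(C)O[Si](CC)(CC)CC)c2)C=C)cc(O[Si](C(C)C)(C(C)C)C(C)C)cc1O[Si](C(C)C)(C(C)C)C(C)C | intermediate
20 | tert-butyldimethylsilyl enol ether of 19 (precursor of the key step) | C=C(O[Si](C)(C)C(C)(C)C)c1c(O[C@H](c2cc(CC=C(C)C)c(OC)c(/C=C/C(C)(C)O[Si](CC)(CC)CC)c2)C=C)cc(O[Si](C(C)C)(C(C)C)C(C)C)cc1O[Si](C(C)C)(C(C)C)C(C)C | intermediate
21 | (S)-2-ArB-4-(tert-butyldimethylsilyloxy)-5,7-bis(triisopropylsilyloxy)-2H-chromene (product of the key step) | CC(C)(C)[Si](C)(C)OC1=C[C@@H](c2cc(CC=C(C)C)c(OC)c(/C=C/C(C)(C)O[Si](CC)(CC)CC)c2)Oc2cc(O[Si](C(C)C)(C(C)C)C(C)C)cc(O[Si](C(C)C)(C(C)C)C(C)C)c12 | intermediate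
22 | (S)-2-ArB-5,7-bis(triisopropylsilyloxy)chroman-4-one (not isolated) | O=C1C[C@@H](c2cc(CC=C(C)C)c(OC)c(/C=C/C(C)(C)O[Si](CC)(CC)CC)c2)Oc2cc(O[Si](C(C)C)(C(C)C)C(C)C)cc(O[Si](C(C)C)(C(C)C)C(C)C)c12 | intermediate
23 | (2S)-5,7-dihydroxy-2-{3-[(E)-3-hydroxy-3-methylbut-1-enyl]-4-methoxy-5-(3-methylbut-2-enyl)phenyl}chroman-4-one | COc1c(/C=C/C(C)(C)O)cc([C@@H]2CC(=O)c3c(O)cc(O)cc3O2)cc1CC=C(C)C | target

## Step count and risk

Total: 14 steps. Longest linear sequence: 13 steps (steps 1 to 9 and 11 to 14); step 10 is the one-step side branch for ring A.

**Step 13 (key step).** The closure onto the hindered 1,1-disubstituted enol ether may stall. The enol ether is flanked on ring A by a silyloxy group that ends up peri to O4 in the product. If closure stalls, catalyst decay to ruthenium hydrides leads to double-bond migration in the allyl ether, or dimerisation through the vinyl groups takes over. Electrocyclic opening of the 2H-chromene by heat or light would also erode C2.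

Fallback: the silyl enol ether is replaced by a smaller methyl enol ether made from an ester. It sets out from carbonate 15 and comes back to the route at 22.
- Methyl 2,4,6-trihydroxybenzoate F1 is bis-silylated as in step 10 to methyl 2-hydroxy-4,6-bis(triisopropylsilyloxy)benzoate F2.
- F2 is etherified with 15 under the conditions of step 11 to the (S)-branched ether F3.
- The ester carbonyl of F3 is methylenated with Cp2TiMe2 (toluene, 65 °C) to the methyl enol ether F4.
- Ring-closing metathesis under the conditions of step 13 gives (S)-2-ArB-4-methoxy-5,7-bis(triisopropylsilyloxy)-2H-chromene F5. Its small methoxy group removes most of the peri congestion.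
- Brief hydrolysis of F5 with aqueous oxalic acid in THF at 0 °C gives 22, which is then desilylated with the reagents of step 14.

**Step 11.** The phenoxide of 18 is chelated to lithium by the ortho acetyl group and is a good leaving group. Attack on the allyliridium intermediate may be slow, and re-ionisation of the product may leak material to the linear ether and lower the enantiomeric purity.

Fallback: the C2–O1 bond is made by an SN2 epoxide opening instead. It sets out from the allylic alcohol 14 and comes back at 19.
- Sharpless epoxidation of 14 (Ti(Oi-Pr)4, L-(+)-diisopropyl tartrate, t-BuOOH, 4 Å sieves, CH2Cl2, −20 °C) gives the (2S,3S)-epoxy alcohol F6.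
- Opening of F6 at the benzylic carbon by phenol 18 with inversion, mediated by Ti(Oi-Pr)4, gives the (2S,3R)-diol F7.
- The diol is removed by a Corey–Winter sequence: thiocarbonyldiimidazole gives the cyclic thionocarbonate F8, and 1,3-dimethyl-2-phenyl-1,3,2-diazaphospholidine (THF, 40 °C) gives the terminal alkene 19.

**Step 14.** Under fluoride the unmasked flavanone may ring-open by retro-oxa-Michael reaction, which racemises C2, and the tertiary silyl ether may be removed only partly.

Fallback: the two events are separated so that no enolate is ever formed. It sets out from 21 and comes back at 23, and it makes no new compound (F0). The enol ether of 21 is hydrolysed by protonation at C3 with aqueous oxalic acid in THF at 0 °C, and 22 is isolated. The aryl and tertiary silyl ethers of 22 are then removed under acidic fluoride (HF·pyridine buffered with pyridine, THF, 0 °C to rt).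

**Step 3.** The tertiary allyl aryl ether may fragment, losing the C5 unit as a diene and returning phenol 1, in competition with the [3,3] shift.

Fallback: steps 1 to 3 are replaced by direct ortho C-prenylation. It sets out from 1 and comes back at 6, and it makes no new compound (F0). The potassium phenoxide of 1 (KOH) is alkylated with 1-bromo-3-methylbut-2-ene in water at rt. C-alkylation can occur only at the single free ortho position, and O-prenylated material is separated and discarded.

## Further compounds

F1 | step 13 | methyl 2,4,6-trihydroxybenzoate (purchased) | COC(=O)c1c(O)cc(O)cc1O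
F2 | step 13 | methyl 2-hydroxy-4,6-bis(triisopropylsilyloxy)benzoate | COC(=O)c1c(O)cc(O[Si](C(C)C)(C(C)C)C(C)C)cc1O[Si](C(C)C)(C(C)C)C(C)C
F3 | step 13 | methyl 2-[(S)-1-ArB-prop-2-enyloxy]-4,6-bis(triisopropylsilyloxy)benzoate | COC(=O)c1c(O[C@H](c2cc(CC=C(C)C)c(OC)c(/C=C/C(C)(C)O[Si](CC)(CC)CC)c2)C=C)cc(O[Si](C(C)C)(C(C)C)C(C)C)cc1O[Si](C(C)C)(C(C)C)C(C)C
F4 | step 13 | (S)-1-ArB-prop-2-enyl 2-(1-methoxyvinyl)-3,5-bis(triisopropylsilyloxy)phenyl ether | C=C(OC)c1c(O[C@H](c2cc(CC=C(C)C)c(OC)c(/C=C/C(C)(C)O[Si](CC)(CC)CC)c2)C=C)cc(O[Si](C(C)C)(C(C)C)C(C)C)cc1O[Si](C(C)C)(C(C)C)C(C)C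
F5 | step 13 | (S)-2-ArB-4-methoxy-5,7-bis(triisopropylsilyloxy)-2H-chromene | COC1=C[C@@H](c2cc(CC=C(C)C)c(OC)c(/C=C/C(C)(C)O[Si](CC)(CC)CC)c2)Oc2cc(O[Si](C(C)C)(C(C)C)C(C)C)cc(O[Si](C(C)C)(C(C)C)C(C)C)c12
F6 | step 11 | [(2S,3S)-3-ArB-oxiran-2-yl]methanol | OC[C@@H]1O[C@H]1c1cc(CC=C(C)C)c(OC)c(/C=C/C(C)(C)O[Si](CC)(CC)CC)c1
F7 | step 11 | (2S,3R)-3-ArB-3-[2-acetyl-3,5-bis(triisopropylsilyloxy)phenoxy]propane-1,2-diol | OC[C@H](O)[C@H](Oc1cc(O[Si](C(C)C)(C(C)C)C(C)C)cc(O[Si](C(C)C)(C(C)C)C(C)C)c1C(C)=O)c1cc(CC=C(C)C)c(OC)c(/C=C/C(C)(C)O[Si](CC)(CC)CC)c1
F8 | step 11 | cyclic thionocarbonate (1,3-dioxolane-2-thione) of diol F7 | S=C1OC[C@H](O1)[C@H](Oc2cc(O[Si](C(C)C)(C(C)C)C(C)C)cc(O[Si](C(C)C)(C(C)C)C(C)C)c2C(C)=O)c2cc(CC=C(C)C)c(OC)c(/C=C/C(C)(C)O[Si](CC)(CC)CC)c2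
F0 | step 14 | none | none
F0 | step 3 | none | none
A1 | alternative 1 | (S)-3-[3,5-bis(triisopropylsilyloxy)phenoxy]-3-[3-iodo-4-methoxy-5-(3-methylbut-2-enyl)phenyl]propanoic acid | OC(=O)C[C@@H](c1cc(CC=C(C)C)c(OC)c(I)c1)Oc1cc(O[Si](C(C)C)(C(C)C)C(C)C)cc(O[Si](C(C)C)(C(C)C)C(C)C)c1
A2 | alternative 1 | (S)-5'-iodo-4'-methoxy-3'-prenyl-5,7-bis(triisopropylsilyloxy)flavanone | O=C1C[C@@H](c2cc(CC=C(C)C)c(OC)c(I)c2)Oc2cc(O[Si](C(C)C)(C(C)C)C(C)C)cc(O[Si](C(C)C)(C(C)C)C(C)C)c12
A3 | alternative 2 | (S)-6-(diazoacetyl)-2-ArB-2,3-dihydropyran-4-one | [N-]=[N+]=CC(=O)C1=CC(=O)C[C@@H](c2cc(CC=C(C)C)c(OC)c(/C=C/C(C)(C)O[Si](CC)(CC)CC)c2)O1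
A4 | alternative 2 | (triisopropylsilyloxy)ethyne | C#CO[Si](C(C)C)(C(C)C)C(C)C
A5 | alternative 2 | (S)-2-ArB-5-hydroxy-7-(triisopropylsilyloxy)chroman-4-one | O=C1C[C@@H](c2cc(CC=C(C)C)c(OC)c(/C=C/C(C)(C)O[Si](CC)(CC)CC)c2)Oc2cc(O[Si](C(C)C)(C(C)C)C(C)C)cc(O)c12
A6 | alternative 3 | 2-diazo-1-[2-(ArB-methoxy)-4,6-bis(triisopropylsilyloxy)phenyl]ethanone | [N-]=[N+]=CC(=O)c1c(OCc2cc(CC=C(C)C)c(OC)c(/C=C/C(C)(C)O[Si](CC)(CC)CC)c2)cc(O[Si](C(C)C)(C(C)C)C(C)C)cc1O[Si](C(C)C)(C(C)C)C(C)C
A7 | alternative 3 | (S)-2-ArB-5,7-bis(triisopropylsilyloxy)chroman-4-one (identical with 22) | O=C1C[C@@H](c2cc(CC=C(C)C)c(OC)c(/C=C/C(C)(C)O[Si](CC)(CC)CC)c2)Oc2cc(O[Si](C(C)C)(C(C)C)C(C)C)cc(O[Si](C(C)C)(C(C)C)C(C)C)c12
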